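## Retrosynthetic overview

1. Target ⇒ (5S)-5-hydroxy-3-ketone. The C3 carbinol is made last by a 1,3-syn boron-chelate reduction, so C5 controls C3.
2. Hydroxy ketone ⇒ benzyl-protected β-peroxy styryl ketone. One hydrogenation removes C1=C2, the O–O bond and three benzyl groups.
3. Key disconnection is C5–O: a catalytic, site- and enantioselective oxa-Michael addition of a hydroperoxide to the β-alkyl arm of a cross-conjugated (1E,4E)-dienone.
4. Dienone ⇒ protected 5-hydroxyvanillin + (E)-6-arylhex-3-en-2-one (C1=C2, Claisen–Schmidt). The enone ⇒ aryl iodide + allyl alcohol + acetonyl ylide (one-pot Heck/Wittig).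
5. Rings: both arenes are bought as such, and no ring is formed in the route.

Chain numbering: C1 carries the 3,4-dihydroxy-5-methoxyphenyl ring (ring A) and C7 carries the 4-hydroxyphenyl ring (ring B). The target is the syn diol, (3R,5S).

Assumption: the facial sense of the cinchona amine in step 4 is assigned by analogy with additions to simple (E)-alk-3-en-2-ones; the quinidine-derived amine is written for (5S), and its quinine-derived pseudoenantiomer replaces it, with nothing else changed, if the first run shows (5R).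

## Route

Step 1
Reactants: 1 3,4-dihydroxy-5-methoxybenzaldehyde (5-hydroxyvanillin)
Product: 2 3,4-bis(benzyloxy)-5-methoxybenzaldehyde
Conditions: BnBr (2.3 equiv), K2CO3 (3 equiv), DMF, 60 °C, N2, 6 h
Reagents that add atoms: benzyl bromide, BrCc1ccccc1
Why: Williamson ether synthesis, in which both catechol phenoxides are alkylated by the reactive benzylic bromide, and benzyl is chosen because it leaves in the same hydrogenation that later saturates the chain.

Step 2
Reactants: 3 1-(benzyloxy)-4-iodobenzene; 4 prop-2-en-1-ol (allyl alcohol); 5 1-(triphenylphosphoranylidene)propan-2-one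
Product: 7 (3E)-6-[4-(benzyloxy)phenyl]hex-3-en-2-one, via 3-[4-(benzyloxy)phenyl]propanal 6 (not isolated)
Conditions: 4 (1.5 equiv), Pd(OAc)2 (3 mol%), NaHCO3 (2.5 equiv), nBu4NCl (1 equiv), DMF, 45 °C, 16 h; then 5 (1.3 equiv), 23 to 40 °C, 12 h
Reagents that add atoms: none
Why: Mizoroki–Heck arylation of allyl alcohol under ligand-free phase-transfer conditions ends in β-hydride elimination toward the carbinol and enol tautomerisation to aldehyde 6, which the stabilised ylide converts in the same flask by an (E)-selective Wittig olefination, so the self-condensing aldehyde is never handled.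

Step 3
Reactants: 2 3,4-bis(benzyloxy)-5-methoxybenzaldehyde; 7 (3E)-6-[4-(benzyloxy)phenyl]hex-3-en-2-one
Product: 9 (1E,4E)-1-[3,4-bis(benzyloxy)-5-methoxyphenyl]-7-[4-(benzyloxy)phenyl]hepta-1,4-dien-3-one, via racemic aldol adduct 8 (not isolated)
Conditions: aq. NaOH (2 M, 1.2 equiv), EtOH/THF (2:1), 0 to 23 °C, 16 h
Reagents that add atoms: none
Why: Claisen–Schmidt condensation, in which the methyl-side enolate of 7 adds to the non-enolisable aldehyde 2 and irreversible E1cB loss of water to the fully conjugated (E)-styryl ketone pulls the reversible aldol equilibria to 9.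

Step 4
Reactants: 9 (1E,4E)-1-[3,4-bis(benzyloxy)-5-methoxyphenyl]-7-[4-(benzyloxy)phenyl]hepta-1,4-dien-3-one
Product: 10 (1E,5S)-1-[3,4-bis(benzyloxy)-5-methoxyphenyl]-7-[4-(benzyloxy)phenyl]-5-[(2-phenylpropan-2-yl)peroxy]hept-1-en-3-one
Conditions: 9-amino(9-deoxy)epiquinidine [(9R)-6'-methoxycinchonan-9-amine, C20H25N3O] (10 mol%), CF3CO2H (30 mol%), cumene hydroperoxide (1.5 equiv), toluene, 0 to 23 °C, 48 h
Reagents that add atoms: cumene hydroperoxide, CC(C)(OO)c1ccccc1
Why: Proposed new method: site- and enantioselective iminium-catalysed conjugate peroxidation of a cross-conjugated dienone, a substrate class on which this C–O bond formation has not been shown; the primary amine condenses with the C3 ketone to a bis-alkenyl iminium ion in which C5 (β-alkyl arm) is the only truly electrophilic terminus, because the charge on the other arm is drained by the trialkoxyaryl donor and attack at C1 would break the styrene conjugation, the protonated quinuclidine and its trifluoroacetate hold the hydroperoxide by hydrogen bonds and pass its terminal oxygen to one face of C5, which sets (5S), the 2-aminodiene so formed is protonated and hydrolysed faster than it can expel the poor cumyloxide leaving group at or below 23 °C, so peroxide 10 rather than the epoxide is released, and the addition costs no more conjugation than in a simple enone because the styryl ketone stays intact; closest known reaction type: cinchona primary amine salt-catalysed asymmetric oxa-Michael addition of alkyl hydroperoxides to simple acyclic alkyl enones.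

Step 5
Reactants: 10 (1E,5S)-1-[3,4-bis(benzyloxy)-5-methoxyphenyl]-7-[4-(benzyloxy)phenyl]-5-[(2-phenylpropan-2-yl)peroxy]hept-1-en-3-one
Product: 11 (5S)-1-(3,4-dihydroxy-5-methoxyphenyl)-5-hydroxy-7-(4-hydroxyphenyl)heptan-3-one
Conditions: H2 (1 atm), 10% Pd/C, EtOAc/EtOH (1:1), 23 °C, 16 h; filtration under N2
Reagents that add atoms: none
Why: Heterogeneous catalytic hydrogenation and hydrogenolysis, in which Pd/C saturates the enone C=C, cleaves the weak O–O bond without touching C5–O (so 5S is kept) and removes the three aryl benzyl ethers, while the resulting dialkyl ketone is inert at 1 atm and no allylic C–O bond is ever exposed to the catalyst.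

Step 6
Reactants: 11 (5S)-1-(3,4-dihydroxy-5-methoxyphenyl)-5-hydroxy-7-(4-hydroxyphenyl)heptan-3-one
Product: 13 (3R,5S)-1-(3,4-dihydroxy-5-methoxyphenyl)-7-(4-hydroxyphenyl)heptane-3,5-diol, via diethylboron chelate 12 (not isolated)
Conditions: Et2BOMe (3.5 equiv), THF/MeOH (4:1), −78 °C, 1 h; NaBH4 (4 equiv), −78 °C, 4 h; aq. pH 6 buffer, then MeOH co-evaporation; Ar
Reagents that add atoms: diethylmethoxyborane, CCB(CC)OC (its Et2B group is found only in 12)
Why: Narasaka–Prasad reduction, in which the C5 borinate chelates the C3 ketone in a six-membered half-chair with the C5 side chain pseudo-equatorial and external hydride attacks axially, giving the 1,3-syn diol and thus (3R), with the extra Et2BOMe and NaBH4 covering the three phenols.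

## Compound list

1 | 3,4-dihydroxy-5-methoxybenzaldehyde (5-hydroxyvanillin) | COc1cc(C=O)cc(O)c1O | starting material
2 | 3,4-bis(benzyloxy)-5-methoxybenzaldehyde | COc1cc(C=O)cc(OCc2ccccc2)c1OCc1ccccc1 | intermediate
3 | 1-(benzyloxy)-4-iodobenzene | Ic1ccc(OCc2ccccc2)cc1 | starting material
4 | prop-2-en-1-ol (allyl alcohol) | C=CCO | starting material
5 | 1-(triphenylphosphoranylidene)propan-2-one | CC(=O)C=P(c1ccccc1)(c1ccccc1)c1ccccc1 | starting material
6 | 3-[4-(benzyloxy)phenyl]propanal (not isolated) | O=CCCc1ccc(OCc2ccccc2)cc1 | intermediate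
7 | (3E)-6-[4-(benzyloxy)phenyl]hex-3-en-2-one | CC(=O)/C=C/CCc1ccc(OCc2ccccc2)cc1 | intermediate
8 | racemic (4E)-1-[3,4-bis(benzyloxy)-5-methoxyphenyl]-7-[4-(benzyloxy)phenyl]-1-hydroxyhept-4-en-3-one (not isolated) | COc1cc(C(O)CC(=O)/C=C/CCc2ccc(OCc3ccccc3)cc2)cc(OCc2ccccc2)c1OCc1ccccc1 | intermediate
9 | (1E,4E)-1-[3,4-bis(benzyloxy)-5-methoxyphenyl]-7-[4-(benzyloxy)phenyl]hepta-1,4-dien-3-one | COc1cc(/C=C/C(=O)/C=C/CCc2ccc(OCc3ccccc3)cc2)cc(OCc2ccccc2)c1OCc1ccccc1 | intermediate
10 | (1E,5S)-1-[3,4-bis(benzyloxy)-5-methoxyphenyl]-7-[4-(benzyloxy)phenyl]-5-[(2-phenylpropan-2-yl)peroxy]hept-1-en-3-one | COc1cc(/C=C/C(=O)C[C@@H](OOC(C)(C)c2ccccc2)CCc2ccc(OCc3ccccc3)cc2)cc(OCc2ccccc2)c1OCc1ccccc1 | intermediate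
11 | (5S)-1-(3,4-dihydroxy-5-methoxyphenyl)-5-hydroxy-7-(4-hydroxyphenyl)heptan-3-one | COc1cc(CCC(=O)C[C@@H](O)CCc2ccc(O)cc2)cc(O)c1O | intermediate
12 | (5S)-5-[(diethylboranyl)oxy]-1-(3,4-dihydroxy-5-methoxyphenyl)-7-(4-hydroxyphenyl)heptan-3-one, boron chelated by the C3 ketone oxygen (not isolated) | COc1cc(CCC(=O)C[C@@H](OB(CC)CC)CCc2ccc(O)cc2)cc(O)c1O | intermediate
13 | (3R,5S)-1-(3,4-dihydroxy-5-methoxyphenyl)-7-(4-hydroxyphenyl)heptane-3,5-diol | COc1cc(CC[C@@H](O)C[C@@H](O)CCc2ccc(O)cc2)cc(O)c1O | target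

## Step count and risks

Total steps: 6. Longest linear sequence: 5 (steps 2, 3, 4, 5, 6 from 3, or steps 1, 3, 4, 5, 6 from 1).

**Step 4 (the new C–O bond formation).**
- Possible failures: slow condensation of the bulky amine with a doubly vinylogous ketone, loss of ee through two iminium geometries, or drift to the 4,5-epoxide.
- Fallback, known chemistry, sets out from 9 and comes back at 11.
- Copper-catalysed asymmetric conjugate borylation puts boron on C5 of the more reactive β-alkyl arm. Conditions are CuCl (5 mol%), NaOtBu (5 mol%), (S)-1-[(R)-2-(diphenylphosphino)ferrocenyl]ethyldicyclohexylphosphine (5 mol%, ligand enantiomer chosen for 5S), B2pin2 (1.0 equiv), MeOH (2 equiv), THF, 0 °C.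
- The product is (1E,5S)-1-[3,4-bis(benzyloxy)-5-methoxyphenyl]-7-[4-(benzyloxy)phenyl]-5-(4,4,5,5-tetramethyl-1,3,2-dioxaborolan-2-yl)hept-1-en-3-one F1.
- NaBO3·4H2O in THF/H2O turns the C–B bond into the C5–O bond with retention and gives (1E,5S)-1-[3,4-bis(benzyloxy)-5-methoxyphenyl]-7-[4-(benzyloxy)phenyl]-5-hydroxyhept-1-en-3-one F2.
- H2 over 10% Pd/C in EtOAc/EtOH then leads to 11.

**Step 3 (Claisen–Schmidt on a γ-enolisable enone).**
- Possible failures: extended-dienolate α-attack, Michael self-addition of 7, or a sluggish reaction with the electron-rich aldehyde.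
- Fallback sets out from 2 and from 6 (worked up out of the Heck reaction before any ylide is added) and comes back at 9. It makes C4=C5 instead of C1=C2.
- Compound 2 and excess acetone with aq. NaOH give (3E)-4-[3,4-bis(benzyloxy)-5-methoxyphenyl]but-3-en-2-one F3.
- The kinetic lithium enolate of F3 (LDA, THF, −78 °C) adds to 6 and gives racemic (1E)-1-[3,4-bis(benzyloxy)-5-methoxyphenyl]-7-[4-(benzyloxy)phenyl]-5-hydroxyhept-1-en-3-one F4.
- Catalytic p-TsOH in toluene at 60 °C dehydrates F4 to 9.

**Step 6 (chelate reduction on an unprotected catechol and phenol).**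
- Possible failures: boron tied up by the catechol, lower syn selectivity, or a difficult boron-free isolation of the polar product.
- Fallback sets out from 10 and comes back at 13. It keeps the benzyl groups through the reduction.
- H2 over 10% Pd/C poisoned with 2,2'-bipyridyl (0.5 equiv) in MeOH/THF saturates C1=C2 and cleaves the O–O bond but spares the aryl benzyl ethers. It gives (5S)-1-[3,4-bis(benzyloxy)-5-methoxyphenyl]-7-[4-(benzyloxy)phenyl]-5-hydroxyheptan-3-one F5.
- Et2BOMe/NaBH4 in THF/MeOH at −78 °C gives (3R,5S)-1-[3,4-bis(benzyloxy)-5-methoxyphenyl]-7-[4-(benzyloxy)phenyl]heptane-3,5-diol F6.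
- Unpoisoned H2 over Pd(OH)2/C in EtOH releases 13.

## Further compounds

F1 | step 4 | (1E,5S)-1-[3,4-bis(benzyloxy)-5-methoxyphenyl]-7-[4-(benzyloxy)phenyl]-5-(4,4,5,5-tetramethyl-1,3,2-dioxaborolan-2-yl)hept-1-en-3-one | COc1cc(/C=C/C(=O)C[C@@H](B2OC(C)(C)C(C)(C)O2)CCc2ccc(OCc3ccccc3)cc2)cc(OCc2ccccc2)c1OCc1ccccc1
F2 | step 4 | (1E,5S)-1-[3,4-bis(benzyloxy)-5-methoxyphenyl]-7-[4-(benzyloxy)phenyl]-5-hydroxyhept-1-en-3-one | COc1cc(/C=C/C(=O)C[C@@H](O)CCc2ccc(OCc3ccccc3)cc2)cc(OCc2ccccc2)c1OCc1ccccc1
F3 | step 3 | (3E)-4-[3,4-bis(benzyloxy)-5-methoxyphenyl]but-3-en-2-one | COc1cc(/C=C/C(C)=O)cc(OCc2ccccc2)c1OCc1ccccc1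
F4 | step 3 | racemic (1E)-1-[3,4-bis(benzyloxy)-5-methoxyphenyl]-7-[4-(benzyloxy)phenyl]-5-hydroxyhept-1-en-3-one | COc1cc(/C=C/C(=O)CC(O)CCc2ccc(OCc3ccccc3)cc2)cc(OCc2ccccc2)c1OCc1ccccc1
F5 | step 6 | (5S)-1-[3,4-bis(benzyloxy)-5-methoxyphenyl]-7-[4-(benzyloxy)phenyl]-5-hydroxyheptan-3-one | COc1cc(CCC(=O)C[C@@H](O)CCc2ccc(OCc3ccccc3)cc2)cc(OCc2ccccc2)c1OCc1ccccc1
F6 | step 6 | (3R,5S)-1-[3,4-bis(benzyloxy)-5-methoxyphenyl]-7-[4-(benzyloxy)phenyl]heptane-3,5-diol | COc1cc(CC[C@@H](O)C[C@@H](O)CCc2ccc(OCc3ccccc3)cc2)cc(OCc2ccccc2)c1OCc1ccccc1
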